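The hydroazulene is cut into a three-carbon unit C5–C6–C7 and a four-carbon unit C8–C9–C10–C1 (daucane numbering: C1 quaternary, C4 carbinol, C5 ring-fusion CH, C6 ester carbon, C10 ketone). The key step, a silyl-triflate-catalysed intramolecular (4+3) cycloaddition of an epoxy enolsilane, forms C1–C5 and C7–C8 and so closes the five- and the seven-membered ring from an open chain. It exploits the 1,3-relationship of the C6 oxygen and the C4 tertiary hydroxyl (C4–C5 epoxide beside a C6 enolsilane, a latent oxyallyl cation) and the C10 ketone (2-silyloxydiene C1=C10–C9=C8). Ketone reduction, vanilloylation, Saegusa oxidation and desilylation finish the route.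

Key step: step 10

Remark on the chemistry: daucane numbering is used for the bicyclic compounds (C1 ring-fusion carbon with CH3, C2, C3, C4 carbinol carbon with isopropyl, C5 ring-fusion CH, C6, C7, C8 with CH3, C9, C10). Centres that are erased later (the methyl-bearing carbon of 8–17, C8 of 20, 21 and 26) and the geometry of the tetrasubstituted enol ether of 18 are not controlled, and these compounds are used as mixtures.

Step 1
Reactants: 1 3-methylbut-1-yne; 2 N-methoxy-N-methylacetamide
Product: 4 5-methylhex-3-yn-2-one, via lithium 3-methylbut-1-yn-1-ide 3 (not isolated)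
Conditions: n-BuLi, THF, −78 °C; then 2, −78 → 0 °C; aq NH4Cl
Reagents that add atoms: none
Why: Acylation of the lithium acetylide by the Weinreb amide (Weinreb ketone synthesis) should stop at the ynone because the chelated tetrahedral adduct survives until work-up.

Step 2
Reactants: 4 5-methylhex-3-yn-2-one
Product: 5 (2S)-5-methylhex-3-yn-2-ol
Conditions: Ru[(S,S)-TsDPEN](p-cymene) (0.5 mol %), i-PrOH, rt
Reagents that add atoms: none
Why: Noyori asymmetric transfer hydrogenation of an alkynyl methyl ketone, in which the alkyne takes the place of the aryl group in the CH/π-controlled transition state, should set the (S)-carbinol with the (S,S)-catalyst and leave the triple bond untouched.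

Step 3
Reactants: 5 (2S)-5-methylhex-3-yn-2-ol
Product: 7 (2S,3Z)-4-iodo-5-methylhex-3-en-2-ol, via cyclic alkenylalanate 6 (not isolated)
Conditions: NaAlH2(OCH2CH2OMe)2 (Red-Al), THF, 0 °C → rt; then I2, −78 °C; aqueous work-up
Reagents that add atoms: iodine, II
Why: Hydroxyl-directed trans-hydroalumination should place aluminium on the distal alkyne carbon in a five-membered alanate, and iodinolysis with retention should give the iodoalkene with iodine cis to the carbinol carbon (hydroalumination–iodination of a propargylic alcohol), the carbinol centre being untouched.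

Step 4
Reactants: 8 2-methylbut-3-enoic acid
Product: 10 N-methoxy-N,2-dimethylbut-3-enamide, via acyl imidazole 9 (not isolated)
Conditions: CDI, CH2Cl2, 0 °C → rt; then MeNHOMe·HCl, rt
Reagents that add atoms: N,O-dimethylhydroxylamine hydrochloride, CNOC.Cl
Why: Activation as the acyl imidazole and aminolysis (Weinreb amide formation) proceeds without added strong base, so the double bond should not move into conjugation.

Step 5
Reactants: 10 N-methoxy-N,2-dimethylbut-3-enamide; 7 (2S,3Z)-4-iodo-5-methylhex-3-en-2-ol
Product: 12 (5E,7S)-7-hydroxy-N-methoxy-N,2-dimethyl-5-(propan-2-yl)oct-5-enamide, via B-alkyl-9-BBN borane 11 (not isolated)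
Conditions: 10, 9-BBN, THF, 0 °C → rt; then 7, Pd(dppf)Cl2 (5 mol %), AsPh3, Cs2CO3, DMF/H2O, rt
Reagents that add atoms: none
Why: 9-BBN should add anti-Markovnikov to the monosubstituted alkene and the B-alkyl Suzuki–Miyaura coupling replaces iodine with retention of alkene geometry, so the new chain ends cis to the carbinol carbon and the isopropyl group trans, with the free hydroxyl and the amide tolerated.

Step 6
Reactants: 12 (5E,7S)-7-hydroxy-N-methoxy-N,2-dimethyl-5-(propan-2-yl)oct-5-enamide; 13 (E)-1-bromoprop-1-ene
Product: 15 (2E,8E,10S)-10-hydroxy-5-methyl-8-(propan-2-yl)undeca-2,8-dien-4-one, via (E)-prop-1-enyllithium 14 (not isolated)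
Conditions: 13, t-BuLi, Et2O, −78 °C; then 12, THF, −78 → −20 °C; aq NH4Cl
Reagents that add atoms: none
Why: Bromine–lithium exchange with retention gives the (E)-alkenyllithium, whose addition to the Weinreb amide (one further equivalent is consumed by the hydroxyl) should stop at the chelated adduct and give the (E)-enone on work-up (Weinreb ketone synthesis).

Step 7
Reactants: 15 (2E,8E,10S)-10-hydroxy-5-methyl-8-(propan-2-yl)undeca-2,8-dien-4-one
Product: 16 (2E)-7-[(2R,3R)-3-[(1S)-1-hydroxyethyl]-2-(propan-2-yl)oxiran-2-yl]-5-methylhept-2-en-4-one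
Conditions: mCPBA, CH2Cl2, 0 °C
Reagents that add atoms: 3-chloroperoxybenzoic acid, OOC(=O)c1cccc(Cl)c1
Why: Hydroxyl-directed (Henbest) epoxidation of the electron-rich trisubstituted alkene, the enone being inert, should deliver oxygen syn to the (S)-hydroxyl in the conformer that minimises allylic 1,3-strain with the cis CH2 group, setting both oxirane centres (threo selectivity).

Step 8
Reactants: 16 (2E)-7-[(2R,3R)-3-[(1S)-1-hydroxyethyl]-2-(propan-2-yl)oxiran-2-yl]-5-methylhept-2-en-4-one
Product: 17 (2E)-7-[(2R,3S)-3-acetyl-2-(propan-2-yl)oxiran-2-yl]-5-methylhept-2-en-4-one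
Conditions: Dess–Martin periodinane, pyridine, CH2Cl2, rt
Reagents that add atoms: none
Why: Dess–Martin oxidation of the secondary alcohol should give the epoxy ketone without touching epoxide or enone, the stereochemical information of the carbinol now residing in the oxirane.

Step 9
Reactants: 17 (2E)-7-[(2R,3S)-3-acetyl-2-(propan-2-yl)oxiran-2-yl]-5-methylhept-2-en-4-one
Product: 18 (2R,3S)-2-[(5E)-3-methyl-4-(triethylsilyloxy)hepta-3,5-dien-1-yl]-2-(propan-2-yl)-3-[1-(triethylsilyloxy)ethenyl]oxirane
Conditions: LiN(i-Pr)2 (LDA), Et3SiCl (in-situ quench), THF, −78 °C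
Reagents that add atoms: chlorotriethylsilane, CC[Si](Cl)(CC)CC
Why: Kinetic deprotonation with in-situ silyl trapping (silyl enol ether formation) should enolise the methyl ketone at CH3 and the enone at its α′-methine, giving the enolsilane and the cross-conjugated 2-silyloxydiene in one operation without a Lewis acid that could open the epoxide.

Step 10
Reactants: 18 (2R,3S)-2-[(5E)-3-methyl-4-(triethylsilyloxy)hepta-3,5-dien-1-yl]-2-(propan-2-yl)-3-[1-(triethylsilyloxy)ethenyl]oxirane
Product: 20 4β,10-bis(triethylsilyloxy)dauc-9-en-6-one, via O-silylated enone cation 19 (not isolated)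
Conditions: Et3SiOTf (10 mol %), CH2Cl2, −78 °C; then Et3N
Reagents that add atoms: none
Why: Et3SiOTf silylates the epoxide oxygen, the C5–O bond next to the enolsilane ionises as the nucleophilic terminus C1 of the silyl dienol ether attacks C5 from the face opposite the departing oxygen, the resulting O-silylated enone 19 is closed at C8 by the C7 terminus of the enolsilane, and the C6 silyloxocarbenium ion then hands its silyl group to the next epoxide. The closest known reaction type is the silyl-triflate-catalysed intramolecular (4+3) cycloaddition of epoxy enolsilanes with tethered dienes such as furans, which opens the epoxide with inversion; here the 4π partner is a 2-silyloxydiene, so the two bonds should form one after the other. The cyclopentane closes in a 5-exo-trig mode with respect to C1=C10 (endo with respect to the epoxide, both of whose carbons end in the ring) and the cycloheptane in a 7-endo-trig Mukaiyama–Michael mode. C4 is carried over unchanged, C5 is set by inversion at the epoxide carbon, C1 by the alkylation transition state, in which the methyl group and not the bulky silyloxydienyl arm should lie next to the C6 enolsilane substituent on C5 (1β-methyl trans to 5α-H), and C8 is not controlled and is erased in step 14. The step needs conjugate capture at C8 instead of carbonyl capture at C10, and epoxide opening at C5 and not at the tertiary C4: the first is the normal course of enolsilanes with O-silylated enones and avoids a bond to a carbon flanked by the quaternary C1, the second rests on the enolsilane making C5–O the allylic bond and on the tethered nucleophile reaching only C5 through a five-membered transition state.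

Step 11
Reactants: 20 4β,10-bis(triethylsilyloxy)dauc-9-en-6-one
Product: 21 4β,10-bis(triethylsilyloxy)dauc-9-en-6β-ol
Conditions: LiBH(s-Bu)3 (L-Selectride), THF, −78 °C; aq NH4Cl
Reagents that add atoms: none
Why: The bulky hydride should add to the C6 ketone from the α-face, anti to the 1,3-related angular β-methyl on C1 and the β-silyloxy group on C4 (as in the reduction of trans-fused 6-oxo steroids), setting the 6β-alcohol while the silyl enol ether masks C10 (diastereoselective ketone reduction).

Step 12
Reactants: 22 4-hydroxy-3-methoxybenzoic acid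
Product: 24 4-(tert-butyldimethylsilyloxy)-3-methoxybenzoic acid, via bis-TBS derivative 23 (not isolated)
Conditions: TBSCl, imidazole, DMF, rt; then AcOH/THF/H2O, rt
Reagents that add atoms: tert-butyldimethylsilyl chloride, CC(C)(C)[Si](C)(C)Cl
Why: Silylation of both acidic groups followed by selective hydrolysis of the labile silyl ester should leave the phenol protected as its TBS ether (protecting-group installation).

Step 13
Reactants: 21 4β,10-bis(triethylsilyloxy)dauc-9-en-6β-ol; 24 4-(tert-butyldimethylsilyloxy)-3-methoxybenzoic acid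
Product: 26 4β,10-bis(triethylsilyloxy)dauc-9-en-6β-yl 4-(tert-butyldimethylsilyloxy)-3-methoxybenzoate, via mixed anhydride 25 (not isolated)
Conditions: 24, 2,4,6-trichlorobenzoyl chloride, Et3N, toluene, rt; then 21, DMAP, toluene, rt → 50 °C
Reagents that add atoms: none
Why: Yamaguchi esterification through the mixed anhydride and DMAP should acylate the hindered secondary alcohol with retention at C6 under non-acidic conditions that preserve the silyl enol ether.

Step 14
Reactants: 26 4β,10-bis(triethylsilyloxy)dauc-9-en-6β-yl 4-(tert-butyldimethylsilyloxy)-3-methoxybenzoate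
Product: 27 10-oxo-4β-(triethylsilyloxy)dauc-8-en-6β-yl 4-(tert-butyldimethylsilyloxy)-3-methoxybenzoate
Conditions: Pd(OAc)2 (1.1 equiv), MeCN, rt
Reagents that add atoms: none
Why: In the Saegusa–Ito oxidation the silyl enol ether transmetalates to a palladium enolate bound at C9, and β-hydride elimination, possible only toward C8–H because C1 is quaternary, should give the C8=C9 enone regiospecifically and erase the C8 centre.

Step 15
Reactants: 27 10-oxo-4β-(triethylsilyloxy)dauc-8-en-6β-yl 4-(tert-butyldimethylsilyloxy)-3-methoxybenzoate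
Product: 28 (1S,4R,5S,6R)-4β-hydroxy-10-oxodauc-8-en-6β-yl 4-hydroxy-3-methoxybenzoate
Conditions: Bu4NF, AcOH, THF, 0 °C → rt
Reagents that add atoms: none
Why: Buffered fluoride (desilylation) should cleave the aryl TBS ether and the tertiary triethylsilyl ether in one operation without touching the ester or the enone.

Compound list
1 | 3-methylbut-1-yne | CC(C)C#C | starting material
2 | N-methoxy-N-methylacetamide | CC(=O)N(C)OC | starting material
3 | lithium 3-methylbut-1-yn-1-ide | CC(C)C#C[Li] | intermediate
4 | 5-methylhex-3-yn-2-one | CC(=O)C#CC(C)C | intermediate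
5 | (2S)-5-methylhex-3-yn-2-ol | C[C@H](O)C#CC(C)C | intermediate
6 | sodium cyclic alkenylalanate (1-oxa-2-aluminacyclopent-3-ene ate complex from 5) | C[C@@H]1O[Al-](OCCOC)(OCCOC)C(C(C)C)=C1.[Na+] | intermediate
7 | (2S,3Z)-4-iodo-5-methylhex-3-en-2-ol | C[C@H](O)/C=C(\I)C(C)C | intermediate
8 | 2-methylbut-3-enoic acid (racemic) | C=CC(C)C(=O)O | starting material
9 | 1-(2-methylbut-3-enoyl)imidazole | C=CC(C)C(=O)n1ccnc1 | intermediate
10 | N-methoxy-N,2-dimethylbut-3-enamide (racemic) | C=CC(C)C(=O)N(C)OC | intermediate
11 | 4-(9-borabicyclo[3.3.1]nonan-9-yl)-N-methoxy-N,2-dimethylbutanamide | CON(C)C(=O)C(C)CCB1C2CCCC1CCC2 | intermediate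
12 | (5E,7S)-7-hydroxy-N-methoxy-N,2-dimethyl-5-(propan-2-yl)oct-5-enamide (C2 epimers) | CON(C)C(=O)C(C)CC/C(C(C)C)=C\[C@H](C)O | intermediate
13 | (E)-1-bromoprop-1-ene | C/C=C/Br | starting material
14 | (E)-prop-1-enyllithium | C/C=C/[Li] | intermediate
15 | (2E,8E,10S)-10-hydroxy-5-methyl-8-(propan-2-yl)undeca-2,8-dien-4-one (C5 epimers) | C/C=C/C(=O)C(C)CC/C(C(C)C)=C\[C@H](C)O | intermediate
16 | (2E)-7-[(2R,3R)-3-[(1S)-1-hydroxyethyl]-2-(propan-2-yl)oxiran-2-yl]-5-methylhept-2-en-4-one (C5 epimers) | C[C@H](O)[C@H]1O[C@@]1(C(C)C)CCC(C)C(=O)/C=C/C | intermediate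
17 | (2E)-7-[(2R,3S)-3-acetyl-2-(propan-2-yl)oxiran-2-yl]-5-methylhept-2-en-4-one (C5 epimers) | CC(=O)[C@H]1O[C@@]1(C(C)C)CCC(C)C(=O)/C=C/C | intermediate
18 | (2R,3S)-2-[(5E)-3-methyl-4-(triethylsilyloxy)hepta-3,5-dien-1-yl]-2-(propan-2-yl)-3-[1-(triethylsilyloxy)ethenyl]oxirane (both geometries at the tetrasubstituted enol ether) | C=C(O[Si](CC)(CC)CC)[C@H]1O[C@@]1(C(C)C)CCC(C)=C(O[Si](CC)(CC)CC)/C=C/C | intermediate
19 | monocyclic O-silylated enone cation (triflate): cyclopentane with the C6 enolsilane on C5, the triethylsilyloxy and isopropyl groups on C4, and methyl plus the silyloxocarbenium arm on C1 | C=C(O[Si](CC)(CC)CC)[C@H]1[C@](O[Si](CC)(CC)CC)(C(C)C)CC[C@]1(C)C(=[O+][Si](CC)(CC)CC)/C=C/C.[O-]S(=O)(=O)C(F)(F)F | intermediate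
20 | 4β,10-bis(triethylsilyloxy)dauc-9-en-6-one (trans-fused, 1β-CH3, 5α-H; C8 epimers) | O=C1CC(C)C=C(O[Si](CC)(CC)CC)[C@@]2(C)CC[C@@](O[Si](CC)(CC)CC)(C(C)C)[C@H]12 | intermediate
21 | 4β,10-bis(triethylsilyloxy)dauc-9-en-6β-ol | O[C@@H]1CC(C)C=C(O[Si](CC)(CC)CC)[C@@]2(C)CC[C@@](O[Si](CC)(CC)CC)(C(C)C)[C@H]12 | intermediate
22 | 4-hydroxy-3-methoxybenzoic acid (vanillic acid) | COc1cc(C(=O)O)ccc1O | starting material
23 | tert-butyldimethylsilyl 4-(tert-butyldimethylsilyloxy)-3-methoxybenzoate | COc1cc(C(=O)O[Si](C)(C)C(C)(C)C)ccc1O[Si](C)(C)C(C)(C)C | intermediate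
24 | 4-(tert-butyldimethylsilyloxy)-3-methoxybenzoic acid | COc1cc(C(=O)O)ccc1O[Si](C)(C)C(C)(C)C | intermediate
25 | 4-(tert-butyldimethylsilyloxy)-3-methoxybenzoic 2,4,6-trichlorobenzoic anhydride | COc1cc(C(=O)OC(=O)c2c(Cl)cc(Cl)cc2Cl)ccc1O[Si](C)(C)C(C)(C)C | intermediate
26 | 4β,10-bis(triethylsilyloxy)dauc-9-en-6β-yl 4-(tert-butyldimethylsilyloxy)-3-methoxybenzoate | COc1cc(C(=O)O[C@@H]2CC(C)C=C(O[Si](CC)(CC)CC)[C@@]3(C)CC[C@@](O[Si](CC)(CC)CC)(C(C)C)[C@H]23)ccc1O[Si](C)(C)C(C)(C)C | intermediate
27 | 10-oxo-4β-(triethylsilyloxy)dauc-8-en-6β-yl 4-(tert-butyldimethylsilyloxy)-3-methoxybenzoate | COc1cc(C(=O)O[C@@H]2CC(C)=CC(=O)[C@@]3(C)CC[C@@](O[Si](CC)(CC)CC)(C(C)C)[C@H]23)ccc1O[Si](C)(C)C(C)(C)C | intermediate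
28 | (1S,4R,5S,6R)-4β-hydroxy-10-oxodauc-8-en-6β-yl 4-hydroxy-3-methoxybenzoate | COc1cc(C(=O)O[C@@H]2CC(C)=CC(=O)[C@@]3(C)CC[C@@](O)(C(C)C)[C@H]23)ccc1O | target

Total step count: 15. Longest linear sequence: 13 steps (steps 1–3, 5–11, 13–15).

Steps most likely to fail

Step 10 (key step). The process at risk is interruption after the first C–C bond: cation 19 may lose its silyl group, or the seven-membered ring may close too slowly, so that no bicycle forms. The facial preference at C1 is also a prediction. The fallback completes the annulation stepwise. It sets out from 18: Et3SiOTf (1.1 equiv) with 2,6-di-tert-butylpyridine in CH2Cl2 at −78 °C and an aqueous acidic quench should give the monocyclic diketone F1. t-BuOK in t-BuOH/THF then closes the seven-membered ring by intramolecular Michael addition of the methyl ketone enolate to the enone (7-endo-trig), giving the 6,10-diketone F2. LiBH(s-Bu)3 at −78 °C should reduce the less hindered C6 ketone (C10 is flanked by the quaternary C1) to the hydroxy ketone F3. Yamaguchi esterification with 24 gives the ester ketone F4, and dehydrogenation of the C10 ketone with IBX in DMSO at 70 °C (only C9 is enolisable) comes back to the route at 27.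

Step 11. The process at risk is poor facial selectivity, that is hydride delivery from the β-face, which gives the 6α-alcohol. The fallback replaces retentive acylation by invertive esterification. It sets out from 20: if the reduction gives mainly the 6α-alcohol F5, this is treated with 24, PPh3 and diisopropyl azodicarboxylate in toluene (Mitsunobu reaction), which inverts C6 and comes back to the route at 26.

Step 14. The process at risk is slow transfer of the hindered triethylsilyl enol ether to palladium, with hydrolysis to the saturated ketone instead of dehydrogenation. The fallback is a selenium-based dehydrogenation. It sets out from 26: PhSeCl in CH2Cl2 at −78 °C should convert the silyl enol ether into the α-phenylselanyl ketone F6. Oxidation with H2O2 and pyridine at 0 °C gives the selenoxide F7, whose syn-elimination toward C8–H comes back to the route at 27.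

Further compounds
F1 | step 10 | monocyclic diketone: cyclopentane with acetyl on C5, triethylsilyloxy and isopropyl on C4, methyl and (E)-but-2-enoyl on C1 | CC(=O)[C@H]1[C@](O[Si](CC)(CC)CC)(C(C)C)CC[C@]1(C)C(=O)/C=C/C
F2 | step 10 | 4β-(triethylsilyloxy)daucane-6,10-dione | O=C1CC(C)CC(=O)[C@@]2(C)CC[C@@](O[Si](CC)(CC)CC)(C(C)C)[C@H]12
F3 | step 10 | 6β-hydroxy-4β-(triethylsilyloxy)daucan-10-one | O[C@@H]1CC(C)CC(=O)[C@@]2(C)CC[C@@](O[Si](CC)(CC)CC)(C(C)C)[C@H]12
F4 | step 10 | 10-oxo-4β-(triethylsilyloxy)daucan-6β-yl 4-(tert-butyldimethylsilyloxy)-3-methoxybenzoate | COc1cc(C(=O)O[C@@H]2CC(C)CC(=O)[C@@]3(C)CC[C@@](O[Si](CC)(CC)CC)(C(C)C)[C@H]23)ccc1O[Si](C)(C)C(C)(C)C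
F5 | step 11 | 4β,10-bis(triethylsilyloxy)dauc-9-en-6α-ol | O[C@H]1CC(C)C=C(O[Si](CC)(CC)CC)[C@@]2(C)CC[C@@](O[Si](CC)(CC)CC)(C(C)C)[C@H]12
F6 | step 14 | 10-oxo-9-(phenylselanyl)-4β-(triethylsilyloxy)daucan-6β-yl 4-(tert-butyldimethylsilyloxy)-3-methoxybenzoate | COc1cc(C(=O)O[C@@H]2CC(C)C([Se]c4ccccc4)C(=O)[C@@]3(C)CC[C@@](O[Si](CC)(CC)CC)(C(C)C)[C@H]23)ccc1O[Si](C)(C)C(C)(C)C
F7 | step 14 | selenoxide of F6 | COc1cc(C(=O)O[C@@H]2CC(C)C([Se](=O)c4ccccc4)C(=O)[C@@]3(C)CC[C@@](O[Si](CC)(CC)CC)(C(C)C)[C@H]23)ccc1O[Si](C)(C)C(C)(C)C
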